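The earlier runs and the new flask come from a simulation with made-up constants.

How long can Tuesday's flask stand and still hold the most E, within 2.5 min, and how much E is that?

| flask | X | L | Q | remark | time |
|---|---|---|---|---|---|
| Tuesday's | 43 mM | 34.4 mM | 22 µM | the very flask that is asked about, followed so far |  |
| Thursday's | 43 mM | 52 mM | 22 µM | run made earlier |  |
| flask | 43 mM | 34.4 mM | 22 µM |  | 2.5 min |

| run | time / s | E / % | J / % |
|---|---|---|---|
| Tuesday's | 12.0 | 50 | 2 |
| Tuesday's | 20.0 | 66 | 3 |
| Tuesday's | 40.0 | 79 | 8 |
| Tuesday's | 80.0 | 75 | 25 |
| Thursday's | 12.0 | 48 | 4 |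
| Thursday's | 25.0 | 70 | 9 |
| Thursday's | 50.0 | 74 | 23 |
| Thursday's | 120 | 53 | 46 |

(readings scatter by 1.5 percentage points)

- the best time, 2.5 min at the latest, for E
- the amount of E, in percent of the X charged, at that time

- the numbers in the tables scatter by 1.5 percentage points (one standard deviation)

I reckon in rates. In Tuesday's run the making of E starts at a fraction kX = 0.0586 /s of the charge, read from the E and J readings at 20.0 s, and it slows by a factor e in each 17.1 s as cX falls. The use of E starts from nothing and grows with E: J at 80.0 s over the area under the E readings gives kE = 0.00472 /s, a smaller constant. Their ratio is 12.4; this ratio s, kX over kE, the selectivity factor, is what I carry. E peaks where making equals use, that is at cE/cX = s. For two first-order steps that comes at the logarithm of s over the difference of the constants, 0.779 min, inside the limit. The top is s raised to minus the inverse of s less one, 80.2% of the X charged.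

The forecast gives 0.8 min and 80%, saying “The peak is therefore near 48 s”.

The flask gives 0.786 min and 80.0%.

    X + Q → Q + E (k = 2720 /M/s)
    L + Q + E → Q + J (k = 7130 /M²/s)

At that time Tuesday's flask holds 5.95% X, and L is down to 82.4% of its charge, a fall my constant s does not follow. Put to the 80.0% of E, cE/cX = s gives 6.45% X.

In the scheme cL multiplies the use of E, so I scale s by the charges for a neighbour flask, charged like Tuesday's but with 21 mM of L. It becomes 20.3, with a top of 85.6%. Simulated, that neighbour reaches 85.6%.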